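- No rate constant is given for this flask, so I read what I need from the runs, and what I need is one ratio.

| flask | left-handed substrate | right-handed substrate | reagent | free catalyst | remark | time |
|---|---|---|---|---|---|---|
| Sunday's | 0.50 mM | 0.50 mM | 1.1 equiv | 0.25 mol% | run made earlier |  |
| Friday's | 0.50 mM | 0.50 mM | 1.1 equiv | 1 mol% | run made earlier |  |
| Tuesday's | 0.50 mM | 0.50 mM | 0.55 equiv | 0.5 mol% | run made earlier |  |
| flask | 0.50 mM | 0.50 mM | 1.10 equiv | 0.5 mol% |  | 20 min |

- Sunday's (time / min: right-handed substrate / %, left-handed substrate / %): 1.00: 49.3, 7.8; 1.50: 48.7, 4.5; 2.50: 50.6, 1.6; 4.00: 49.9, 1.1; 8.00: 50.5, 1.9; 12.0: 48.7, 0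
- Friday's (time / min: right-handed substrate / %, left-handed substrate / %): 2.00: 50.5, 1.5; 4.00: 48.8, 0.3; 6.00: 48.8, 0; 8.00: 49.1, 0.8; 10.0: 48.7, 0; 12.0: 46.4, 0.5
- Tuesday's (time / min: right-handed substrate / %, left-handed substrate / %): 1.00: 49.9, 23.7; 3.00: 49.5, 22.5; 6.00: 49.6, 21.7; 8.00: 48.3, 25.5; 12.0: 48.5, 21.0

(readings scatter by 1 percentage point)

- free catalyst is single-handed; left-handed substrate and right-handed substrate are mirror images of each other, charged as a racemate, each of them at the stated concentration

* whether the excess of right-handed substrate over left-handed substrate among what is left of the two reaches 80% by 20 min (no / yes)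
* the highest excess of right-handed substrate over left-handed substrate among what is left of the two up to 20 min

- I work with what is left, not with what is made. Let r be [left-handed substrate]/[right-handed substrate]; the excess asked for is then one minus r, divided by one plus r.
- The wanted 80% therefore needs r at or below 0.111, which I call the ceiling ratio.
- Right-handed substrate reads 50.5% at the first reading of Friday's run and 46.4% at its last, so r moves mostly with left-handed substrate.
- Tuesday's run, with 0.55 equiv of reagent, holds left-handed substrate at about 21.0% by its last reading, so reagent is the limiting reagent there. This flask carries twice that charge, 1.10 equiv, which covers one equivalent of left-handed substrate.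
- Sunday's run, with half this flask's loading of free catalyst, reads r = 0.0924 at 1.50 min, under the ceiling. Friday's run, with twice the loading, reads r = 0.0297 at 2.00 min.
- This flask's loading lies between those two, so my own reckoning is yes, within about 2.00 min. For the top I commit to no figure: Friday's later readings of left-handed substrate lie between 0% and 0.8%, with a scatter of 1 percentage point.
- The forecast says yes and goes further, to a top of 99.9%, on these grounds: the late readings of left-handed substrate are “consistent with zero within the scatter, with no firm floor or rebound”.
- The flask gives yes, with a top of 99.8%.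

    2 free catalyst → spent catalyst B (k = 7000 M⁻¹ s⁻¹)
    reagent + free catalyst + left-handed substrate → free catalyst + left-handed product (k = 8.40 × 10⁸ M⁻² s⁻¹)
    free catalyst → spent catalyst A (k = 0.0130 s⁻¹)
    reagent + free catalyst + right-handed substrate → free catalyst + right-handed product (k = 5.70 × 10⁶ M⁻² s⁻¹)
    2 free catalyst ⇌ resting dimer (K = 2.00 × 10⁷ M⁻¹, k = 6.20 × 10⁵ M⁻¹ s⁻¹)

- This flask reaches the wanted excess after 0.909 min, with 49.3% of right-handed substrate still there. At 20.0 min this flask stands at r = 9.04 × 10⁻⁴, far below the ceiling ratio of 0.111. Tuesday's run, at its last reading, 12.0 min, reads r = 0.433, above that ceiling, which is a read excess of 39.6%.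

Readings and results stem from a simulated flask with made-up constants, noise included.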